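**Plan**

Locants: ring atoms as in the 7-oxabicyclo[4.1.0]heptane core (C-1 methyl-bearing oxirane carbon, C-2 carbonyl, C-3 acyloxy carbon, C-4 side-chain carbon, C-6 oxirane CH); side chain C-1′ (=CH2), C-2′, C-3′ (CHOAc).
Retrosynthesis: cut the senecioate acyl–O bond, then the C-3–O bond (ketone α-hydroxylation), return C-2 to the alcohol level, cut the acetate, then cut C-2′–C-3′ into a ring alkenyl boronate and a homoprenyl carbamate; the boronate goes back through alkenyl triflate and methyl ketone to the isopropenyl group of (R)-carvone.
Enabling feature: C-3′ is a secondary carbinol carbon bonded directly to the sp2 carbon C-2′ of the exocyclic methylene alkene on ring carbon C-4, i.e. an α-branched allylic alcohol. This is the oxidation product of an allylic boronic ester, which forms when the ring-bearing alkenyl group shifts from boron to the α-carbon of a lithiated carbamate (1,2-metallate rearrangement); boron and carbamate are the helpers and leave in the same flask.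
Forward order: the carbocycle comes from carvone; the oxirane ring is closed first (it also shields the ring alkene from ozone); isopropenyl is cut to acetyl and converted to the alkenyl boronate; the side chain is joined; the ketone is restored and C-3 is oxygenated and acylated last.
Stereochemistry: C-4 from (R)-carvone; oxirane face (C-1, C-6) from the cis-carveol hydroxyl by directed epoxidation; C-3′ from (−)-sparteine through stereospecific borylation, 1,2-shift and oxidation; C-3 by attack on the enolate face anti to the C-4 side chain.

Key step: step 8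

**Route**

Step 1
Reactants: 1 (R)-(−)-carvone
Product: 2 (−)-cis-carveol, (1R,5R)-2-methyl-5-(prop-1-en-2-yl)cyclohex-2-en-1-ol
Conditions: NaBH4, CeCl3·7H2O, MeOH, −20 °C
Reagents that add atoms: none
Why: Luche reduction: Ce(III)-promoted 1,2-hydride addition, with axial hydride delivery on the half-chair that carries the isopropenyl group equatorially, should give the pseudo-equatorial alcohol cis to isopropenyl (new carbinol centre, 1R).

Step 2
Reactants: 2 (−)-cis-carveol
Product: 3 (1R,2R,4S,6S)-1-methyl-4-(prop-1-en-2-yl)-7-oxabicyclo[4.1.0]heptan-2-ol (OH, oxirane O and isopropenyl on one ring face)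
Conditions: VO(acac)2 (cat.), t-BuOOH, CH2Cl2, 0 °C → rt
Reagents that add atoms: tert-butyl hydroperoxide, CC(C)(C)OO
Why: Vanadium-catalysed hydroxyl-directed epoxidation: the allylic vanadate ester delivers oxygen to the ring alkene on the face of the OH (also the face of the isopropenyl group), setting both oxirane centres, while the isopropenyl alkene, which has no directing group, should be left untouched.

Step 3
Reactants: 3 epoxy alcohol
Product: 4 tert-butyldimethylsilyl ether of 3 (ring stereocentres unchanged)
Conditions: TBSCl, imidazole, DMAP (cat.), DMF, rt → 40 °C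
Reagents that add atoms: tert-butyldimethylsilyl chloride, CC(C)(C)[Si](C)(C)Cl
Why: Imidazole-mediated silylation stores the future C-2 ketone as a base-stable TBS ether and touches no stereocentre.

Step 4
Reactants: 4 TBS ether
Product: 6 methyl ketone (acetyl in place of the isopropenyl group of 4), via ozonide 5 (not isolated)
Conditions: O3, CH2Cl2, −78 °C; then PPh3, −78 °C → rt
Reagents that add atoms: ozone, [O-][O+]=O
Why: Ozonolysis (Criegee mechanism) cleaves the only remaining C=C, the ring alkene being already masked as the oxirane, and PPh3 reduces the ozonide to the methyl ketone without affecting the oxirane or silyl ether.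

Step 5
Reactants: 6 methyl ketone
Product: 8 alkenyl triflate (1-substituted ethenyl trifluoromethanesulfonate on C-4), via potassium enolate 7 (not isolated)
Conditions: KHMDS, THF, −78 °C; then N-(5-chloro-2-pyridyl)triflimide (Comins' reagent), −78 °C
Reagents that add atoms: N-(5-chloropyridin-2-yl)bis(trifluoromethanesulfonyl)imide, O=S(=O)(N(c1ccc(Cl)cn1)S(=O)(=O)C(F)(F)F)C(F)(F)F
Why: Kinetic deprotonation at the unhindered CH3 and fast O-sulfonylation at −78 °C (enol triflate formation) should give the terminal 1,1-disubstituted alkenyl triflate without equilibration toward the ring methine, so the C-4 centre is kept.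

Step 6
Reactants: 8 alkenyl triflate
Product: 9 alkenyl pinacol boronate (Bpin in place of OTf)
Conditions: B2pin2, PdCl2(PPh3)2 (cat.), PPh3, KOPh, toluene, 50 °C
Reagents that add atoms: bis(pinacolato)diboron, CC1(C)OB(OC1(C)C)B1OC(C)(C)C(C)(C)O1
Why: Miyaura borylation of an alkenyl triflate: oxidative addition to Pd(0), phenoxide-assisted transmetalation with B2pin2 and reductive elimination replace OTf by Bpin with the alkene position unchanged.

Step 7
Reactants: 10 4-methylpent-3-en-1-ol
Product: 11 4-methylpent-3-en-1-yl N,N-diisopropylcarbamate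
Conditions: i-Pr2NCOCl, Et3N, CH2Cl2, reflux
Reagents that add atoms: N,N-diisopropylcarbamoyl chloride, CC(C)N(C(C)C)C(=O)Cl
Why: O-Carbamoylation of the primary alcohol gives the carbamate whose C=O directs α-lithiation and which later serves as the leaving group.

Step 8
Reactants: 11 4-methylpent-3-en-1-yl N,N-diisopropylcarbamate; 9 alkenyl pinacol boronate
Product: 15 (3′R)-allylic alcohol (C-3′ OH; ring still carrying the C-2 OTBS group and the oxirane), via lithiated carbamate 12 (not isolated), via boron ate complex 13 (not isolated), via allylic boronic ester 14 (not isolated)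
Conditions: 11 (excess), s-BuLi, (−)-sparteine, Et2O, −78 °C; then 9, −78 °C, then reflux; then NaOH, H2O2, THF/H2O, 0 °C → rt
Reagents that add atoms: hydrogen peroxide, OO
Why: s-BuLi/(−)-sparteine removes the pro-S α-proton of 11 (carbamate-directed, faster than allylic deprotonation) to give the configurationally stable (S)-lithio carbamate 12, which is borylated by 9 with retention to ate complex 13; on warming, the ring-bearing alkenyl group migrates from boron to carbon anti to the departing carbamate (1,2-metallate rearrangement, inversion at carbon), forming the C-2′–C-3′ bond and allylic boronate 14, whose C–B bond is oxidised with retention to alcohol 15. The closest known reaction type is the lithiation–borylation of primary alkyl carbamates with alkenyl boronic esters followed by oxidation. No ring is closed. The one new stereocentre, C-3′ (R), is fixed by the chiral diamine (reagent control) and relayed by three stereospecific events, so it does not depend on the ring stereocentres. The step needs carbon rather than a pinacol oxygen to migrate, which the sp2 alkenyl group secures, and needs the organolithium to meet only boron, which is secured because every carbonyl group is absent at this stage (ring ketone stored as the TBS ether), the trisubstituted oxirane is inert at −78 °C and no Lewis-acid promoter is added. Oxidation occurs at boron by a 1,2-shift to oxygen, so no allylic transposition is expected.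

Step 9
Reactants: 15 (3′R)-allylic alcohol
Product: 16 C-3′ acetate of 15
Conditions: Ac2O, pyridine, DMAP (cat.), CH2Cl2, rt
Reagents that add atoms: acetic anhydride, CC(=O)OC(C)=O
Why: DMAP-catalysed O-acetylation installs the C-3′ acetate without touching the stereocentre.

Step 10
Reactants: 16 acetate
Product: 17 C-2 alcohol (TBS removed; OH on the face of the oxirane O and the side chain)
Conditions: HF·pyridine, pyridine, THF, 0 °C → rt
Reagents that add atoms: none
Why: Fluoride-driven Si–O cleavage under pyridine buffering should remove the TBS group while the acetate and the trisubstituted oxirane remain.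

Step 11
Reactants: 17 C-2 alcohol
Product: 18 epoxy ketone (C-2 carbonyl; C-3 still CH2)
Conditions: Dess–Martin periodinane, NaHCO3, CH2Cl2, rt
Reagents that add atoms: none
Why: Dess–Martin oxidation under bicarbonate buffer converts the secondary alcohol into the ketone without acid-induced oxirane opening or alkene oxidation.

Step 12
Reactants: 18 epoxy ketone
Product: 20 (3S)-3-hydroxy ketone (OH trans to the C-4 side chain), via sodium enolate 19 (not isolated)
Conditions: NaHMDS, THF, −78 °C; then 2-(phenylsulfonyl)-3-phenyloxaziridine, −78 °C; AcOH quench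
Reagents that add atoms: 2-(phenylsulfonyl)-3-phenyloxaziridine (Davis oxaziridine), O=S(=O)(c1ccccc1)N1OC1c1ccccc1
Why: Davis enolate hydroxylation: NaHMDS deprotonates the ketone at its only enolisable position C-3 much faster than the acetate, and the oxaziridine should transfer oxygen to the enolate face anti to the adjacent C-4 side chain and the oxirane oxygen, giving the 3,4-trans hydroxy ketone, which is also the more stable diequatorial epimer.

Step 13
Reactants: 20 (3S)-3-hydroxy ketone
Product: 21 target, (1S,3S,4S,6S)-4-[(3R)-3-acetoxy-6-methylhepta-1,5-dien-2-yl]-1-methyl-2-oxo-7-oxabicyclo[4.1.0]heptan-3-yl 3-methylbut-2-enoate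
Conditions: 3-methylbut-2-enoic acid, DCC, DMAP (cat.), CH2Cl2, 0 °C → rt
Reagents that add atoms: 3-methylbut-2-enoic acid, CC(C)=CC(=O)O
Why: Steglich esterification acylates the secondary α-hydroxy ketone with the free acid, avoiding the vinylketene pathway that deconjugates the acid chloride under amine bases, and leaves the C-3 centre untouched.

**Compound list**

1 | (R)-(−)-carvone, (5R)-2-methyl-5-(prop-1-en-2-yl)cyclohex-2-en-1-one | C=C(C)[C@@H]1CC=C(C)C(=O)C1 | starting material
2 | (−)-cis-carveol, (1R,5R)-2-methyl-5-(prop-1-en-2-yl)cyclohex-2-en-1-ol | C=C(C)[C@@H]1CC=C(C)[C@H](O)C1 | intermediate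
3 | (1R,2R,4S,6S)-1-methyl-4-(prop-1-en-2-yl)-7-oxabicyclo[4.1.0]heptan-2-ol (OH, oxirane O and isopropenyl all cis) | C=C(C)[C@@H]1C[C@@H]2O[C@]2(C)[C@H](O)C1 | intermediate
4 | tert-butyldimethylsilyl ether of 3 | C=C(C)[C@@H]1C[C@@H]2O[C@]2(C)[C@H](O[Si](C)(C)C(C)(C)C)C1 | intermediate
5 | secondary ozonide of 4 (3-methyl-1,2,4-trioxolan-3-yl in place of isopropenyl; acetal carbon unassigned) | CC3(OCOO3)[C@@H]1C[C@@H]2O[C@]2(C)[C@H](O[Si](C)(C)C(C)(C)C)C1 | intermediate (not isolated)
6 | methyl ketone: acetyl in place of the isopropenyl group of 4 | CC(=O)[C@@H]1C[C@@H]2O[C@]2(C)[C@H](O[Si](C)(C)C(C)(C)C)C1 | intermediate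
7 | terminal potassium enolate of 6 | [K+].C=C([O-])[C@@H]1C[C@@H]2O[C@]2(C)[C@H](O[Si](C)(C)C(C)(C)C)C1 | intermediate (not isolated)
8 | alkenyl triflate: 1-(ring)ethenyl trifluoromethanesulfonate | C=C(OS(=O)(=O)C(F)(F)F)[C@@H]1C[C@@H]2O[C@]2(C)[C@H](O[Si](C)(C)C(C)(C)C)C1 | intermediate
9 | alkenyl pinacol boronate: 2-[1-(ring)ethenyl]-4,4,5,5-tetramethyl-1,3,2-dioxaborolane | C=C(B3OC(C)(C)C(C)(C)O3)[C@@H]1C[C@@H]2O[C@]2(C)[C@H](O[Si](C)(C)C(C)(C)C)C1 | intermediate
10 | 4-methylpent-3-en-1-ol | CC(C)=CCCO | starting material
11 | 4-methylpent-3-en-1-yl N,N-diisopropylcarbamate | CC(C)=CCCOC(=O)N(C(C)C)C(C)C | intermediate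
12 | (S)-1-lithio-4-methylpent-3-en-1-yl N,N-diisopropylcarbamate, as its (−)-sparteine complex | [Li][C@@H](CC=C(C)C)OC(=O)N(C(C)C)C(C)C | intermediate (not isolated)
13 | lithium boronate complex: boron carrying pinacolate, the ring alkenyl group and the (S)-carbamoyloxyalkyl group | [Li+].C=C([C@@H]1C[C@@H]2O[C@]2(C)[C@H](O[Si](C)(C)C(C)(C)C)C1)[B-]3(OC(C)(C)C(C)(C)O3)[C@@H](CC=C(C)C)OC(=O)N(C(C)C)C(C)C | intermediate (not isolated)
14 | allylic pinacol boronate (Bpin on C-3′, configuration as the OH in 15) | C=C([C@@H](CC=C(C)C)B3OC(C)(C)C(C)(C)O3)[C@@H]1C[C@@H]2O[C@]2(C)[C@H](O[Si](C)(C)C(C)(C)C)C1 | intermediate (not isolated)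
15 | (3′R)-allylic alcohol with C-2 OTBS and oxirane | C=C([C@@H](CC=C(C)C)O)[C@@H]1C[C@@H]2O[C@]2(C)[C@H](O[Si](C)(C)C(C)(C)C)C1 | intermediate
16 | C-3′ acetate of 15 | C=C([C@@H](CC=C(C)C)OC(C)=O)[C@@H]1C[C@@H]2O[C@]2(C)[C@H](O[Si](C)(C)C(C)(C)C)C1 | intermediate
17 | C-2 alcohol (TBS removed from 16) | C=C([C@@H](CC=C(C)C)OC(C)=O)[C@@H]1C[C@@H]2O[C@]2(C)[C@H](O)C1 | intermediate
18 | epoxy ketone (C-2 carbonyl, C-3 CH2) | C=C([C@@H](CC=C(C)C)OC(C)=O)[C@@H]1C[C@@H]2O[C@]2(C)C(=O)C1 | intermediate
19 | sodium enolate of 18 (C-2 O–Na, C-2=C-3) | [Na+].C=C([C@@H](CC=C(C)C)OC(C)=O)[C@@H]1C[C@@H]2O[C@]2(C)C([O-])=C1 | intermediate (not isolated)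
20 | (3S)-3-hydroxy ketone, OH trans to the C-4 side chain | C=C([C@@H](CC=C(C)C)OC(C)=O)[C@@H]1C[C@@H]2O[C@]2(C)C(=O)[C@H]1O | intermediate
21 | (1S,3S,4S,6S)-4-[(3R)-3-acetoxy-6-methylhepta-1,5-dien-2-yl]-1-methyl-2-oxo-7-oxabicyclo[4.1.0]heptan-3-yl 3-methylbut-2-enoate | C=C([C@@H](CC=C(C)C)OC(C)=O)[C@@H]1C[C@@H]2O[C@]2(C)C(=O)[C@H]1OC(=O)C=C(C)C | target

**Count and risks**

Total steps: 13. Longest linear sequence: 12 (1 → 21 through steps 1–6 and 8–13).

Step 8. What may go wrong: the ate complex from the α-branched alkenyl boronate may form slowly or revert on warming, so the lithiated carbamate decomposes before the 1,2-shift (low conversion, eroded stereochemical purity at C-3′). Fallback (carbonyl addition instead of a 1,2-metallate shift): it sets out from alkenyl triflate 8 and alcohol 10 and comes back at 15. Alcohol 10 is oxidised with Dess–Martin periodinane/NaHCO3 in CH2Cl2 at 0 °C to 4-methylpent-3-enal F1, used at once because it conjugates readily. Triflate 8 and F1 are joined by a Nozaki–Hiyama–Kishi reaction (CrCl2, cat. NiCl2, chiral oxazoline–sulfonamide ligand, Et3N, THF, rt). The alkenylnickel from oxidative addition transmetalates to chromium(III), which adds only to the aldehyde and should tolerate the unactivated oxirane and the silyl ether. The ligand is meant to set C-3′, and a minor epimer would be removed by chromatography at 15.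

Step 12. What may go wrong: under the basic enolate conditions the side-chain acetate may be deprotonated or attacked by the enolate or the new alkoxide (acyl transfer), and the oxidant may not discriminate the two enolate faces well enough. Fallback (acid-side [3,3] oxygen transfer, no enolate): it sets out from ketone 18 and comes back at 21, replacing steps 12 and 13. Commercial tert-butyl N-hydroxy-N-methylcarbamate is O-acylated with 3-methylbut-2-enoyl chloride (Et3N, CH2Cl2, 0 °C) to tert-butyl N-methyl-N-[(3-methylbut-2-enoyl)oxy]carbamate F2. HCl in dioxane removes the Boc group to give N-methyl-O-(3-methylbut-2-enoyl)hydroxylamine hydrochloride F3. Ketone 18 and F3 in DMSO at rt to 40 °C should condense to the N-acyloxy enamine at C-2/C-3, which undergoes a [3,3]-sigmatropic shift and hydrolysis. This is the known α-acyloxylation of ketones with N-methyl-O-acylhydroxylamine salts, and it would place the senecioate on C-3 directly. The α-acyloxy ketone is epimerisable under these conditions and should settle as the trans-diequatorial isomer 21.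

Step 5. What may go wrong: proton exchange during triflation may generate the more substituted enolate, giving the internal enol triflate and epimerisation at the ring methine C-4. Fallback (Shapiro route, no enol triflate): it sets out from ketone 6 and comes back at boronate 9, by-passing 8. Ketone 6 is condensed with 2,4,6-triisopropylbenzenesulfonyl hydrazide (THF, rt) to the 2,4,6-triisopropylbenzenesulfonylhydrazone F4. n-BuLi (2.2 equiv) in THF/TMEDA, −78 → 0 °C, deprotonates the methyl group of the hydrazone anion, and loss of sulfinate and nitrogen gives the alkenyllithium F5. F5 is trapped at −78 °C with 2-isopropoxy-4,4,5,5-tetramethyl-1,3,2-dioxaborolane to give 9.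

**Further compounds**

F1 | step 8 | 4-methylpent-3-enal | CC(C)=CCC=O
F2 | step 12 | tert-butyl N-methyl-N-[(3-methylbut-2-enoyl)oxy]carbamate | CC(C)=CC(=O)ON(C)C(=O)OC(C)(C)C
F3 | step 12 | N-methyl-O-(3-methylbut-2-enoyl)hydroxylamine hydrochloride | C[NH2+]OC(=O)C=C(C)C.[Cl-]
F4 | step 5 | 2,4,6-triisopropylbenzenesulfonylhydrazone of 6 | CC(=NNS(=O)(=O)c3c(C(C)C)cc(C(C)C)cc3C(C)C)[C@@H]1C[C@@H]2O[C@]2(C)[C@H](O[Si](C)(C)C(C)(C)C)C1
F5 | step 5 | alkenyllithium (Li in place of the Bpin group of 9) | [Li]C(=C)[C@@H]1C[C@@H]2O[C@]2(C)[C@H](O[Si](C)(C)C(C)(C)C)C1
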